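**Plan**

1. Numbering (daucane, used for all intermediates): C1 quaternary carbon (methyl C15), C2, C3, C4 (isopropyl), C5 ring-fusion sp2 carbon, C6, C7, C8 (bears C14H2O), C9 (=CH), C10 (CH2 on C1).
2. Retrosynthesis: cut the ester O–C14 bond and then C8–C14 (carbonylation of the C8 enol triflate); return C10 from C1 to its neighbour C5 (1,2-shift), which turns the seven-membered ring into the six-membered ring of a spiro[4.5]decadienone; cut C5–C6 and C9=C10 of that cyclohexenone (Robinson annulation) to a cyclopentene carbaldehyde and methyl vinyl ketone.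
3. Forward: the five-membered ring comes first, from (R)-limonene by ozonolysis and aldol ring contraction; the six-membered spiro ring is built on C5; it is expanded to the seven-membered ring; C14 and the vanillate come last.
4. Enabling feature: C5 and C1 are neighbours in the five-membered ring, C5 being the α- and C1 the β-carbon of an enal whose formyl carbon is C10. The extended enolate is nucleophilic at C5, so C5–C6 and C9=C10 can close the ring C5–C6–C7–C8–C9–C10; the enone C8(=O)–C9=C10 so formed makes C10 a radical acceptor that can move from C5 to a radical at C1.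
5. Stereochemistry: the single stereocentre (C1, R) stems from C4 of (R)-limonene. The isopropyl group steers the Michael addition to the opposite face of C5 (spiro centre), and the suprafacial shift of C10, which lies cis to isopropyl, carries this over to C1 while C4 and C5 become sp2.

Key step: step 4

**Route**

Step 1
Reactants: 1 (R)-(+)-limonene
Product: 2 (4R)-1-methyl-4-(propan-2-yl)cyclohex-1-ene
Conditions: H2 (1 atm), RhCl(PPh3)3 (1 mol %), benzene, 25 °C
Reagents that add atoms: none
Why: Homogeneous rhodium-catalysed hydrogenation should reduce the unhindered 1,1-disubstituted isopropenyl alkene much faster than the trisubstituted ring alkene, and the stereocentre is not touched.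

Step 2
Reactants: 2 (4R)-1-methyl-4-(propan-2-yl)cyclohex-1-ene
Product: 4 (3R)-6-oxo-3-(propan-2-yl)heptanal, via ozonide 3 (not isolated)
Conditions: O3, CH2Cl2, −78 °C; then Me2S, −78 → 25 °C
Reagents that add atoms: ozone, [O-][O+]=O
Why: Ozonolysis with reductive work-up should cleave the only remaining alkene to the 1,6-keto aldehyde without affecting the stereocentre.

Step 3
Reactants: 4 (3R)-6-oxo-3-(propan-2-yl)heptanal
Product: 5 (5S)-2-methyl-5-(propan-2-yl)cyclopent-1-ene-1-carbaldehyde
Conditions: piperidine (0.2 equiv), AcOH (0.2 equiv), benzene, reflux, Dean–Stark trap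
Reagents that add atoms: none
Why: The aldehyde enamine should add to the methyl ketone (five-membered ring, intramolecular aldol condensation) and dehydrate to the conjugated enal, the isopropyl-bearing centre (now C4) being untouched.

Step 4
Reactants: 5 (5S)-2-methyl-5-(propan-2-yl)cyclopent-1-ene-1-carbaldehyde; 6 methyl vinyl ketone
Product: 8 (4S,5R)-1-methyl-4-(propan-2-yl)spiro[4.5]deca-1,6-dien-8-one, via Michael adduct 7 (not isolated)
Conditions: KOtBu (0.3 equiv), t-BuOH/THF, 0 °C, 6 added slowly; then 50 °C
Reagents that add atoms: none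
Why: KOtBu removes a γ-hydrogen (at C2 or C15) of 5 to give the extended enolate, whose α-carbon C5 adds to the terminal carbon of 6 (C6) while the ring double bond moves out of conjugation to C1=C2; the methyl carbon of the resulting ketone 7 (C9) then condenses with the now non-enolisable aldehyde carbon C10 and water is lost. The closest known reaction type is the Robinson annulation of an α-branched aldehyde to a 4,4-disubstituted cyclohexenone, run through a dienolate as in deconjugative α-alkylation of enals and enones. The six-membered ring closes by a 6-(enolexo)-exo-trig aldol addition of C9 to C10. The new quaternary stereocentre C5 is controlled by the adjacent C4 stereocentre: the isopropyl group blocks one face of the planar enolate, so C6 should enter anti to it and the formyl carbon C10 is left cis to isopropyl. The step needs α- rather than γ-attack of the enolate; this is secured by the larger coefficient at C5 and by the reversibility of the Michael addition under basic conditions, whereas only the α-adduct can close a six-membered ring and dehydrate irreversibly. Should the exocyclic isomer (C1=C15) of the cyclopentene double bond form, it is equally serviceable, since both isomers lead to the same C1 radical in step 5.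

Step 5
Reactants: 8 (4S,5R)-1-methyl-4-(propan-2-yl)spiro[4.5]deca-1,6-dien-8-one
Product: 9 (8aR)-8a-methyl-3-(propan-2-yl)-1,2,4,5-tetrahydroazulen-6(8aH)-one
Conditions: chloro[N,N'-bis(3,5-di-tert-butylsalicylidene)-1,2-cyclohexanediaminato]cobalt (10 mol %), PhSiH3 (10 mol %), degassed benzene (0.02 M), 25–50 °C
Reagents that add atoms: none
Why: Proposed new method: hydrogen-atom transfer from the cobalt hydride to C2 should give the tertiary C1 radical, which adds 3-exo to C10, the β-carbon of the enone (polarity-matched, α-keto-stabilised cyclopropylcarbinyl radical), and opening of the C5–C10 bond moves C10 suprafacially from C5 to C1 (only the unsaturated arm can migrate in a radical, so C6 stays, and C10 on the face cis to isopropyl fixes C1 as R); the tertiary C5 radical then returns the hydrogen atom of C4 to divalent cobalt, giving the tetrasubstituted C4=C5 alkene, which is inert to further hydrogen-atom transfer and should therefore accumulate whatever the relative stability of the spiro and fused skeletons, while trisubstituted isomers re-enter the cycle; the closest known reaction types are cobalt-salen-catalysed alkene isomerisation and cycloisomerisation by hydrogen-atom transfer and the radical 1,2-vinyl (homoallyl–cyclopropylcarbinyl) shift.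

Step 6
Reactants: 9 (8aR)-8a-methyl-3-(propan-2-yl)-1,2,4,5-tetrahydroazulen-6(8aH)-one
Product: 11 (8aR)-8a-methyl-3-(propan-2-yl)-1,2,4,5,8,8a-hexahydroazulen-6-yl trifluoromethanesulfonate, via lithium enolate 10 (not isolated)
Conditions: Li (2.2 equiv), t-BuOH (1.0 equiv), NH3(l)/THF, −78 °C; NH3 evaporated; then PhNTf2, THF, 0 → 25 °C
Reagents that add atoms: N-phenylbis(trifluoromethanesulfonimide), O=S(=O)(N(c1ccccc1)S(=O)(=O)C(F)(F)F)C(F)(F)F
Why: Dissolving-metal reduction of the enone should deliver the C8–C9 enolate regiospecifically despite the hindered β-carbon C10, and O-triflation fixes the C8=C9 double bond (reductive enolate trapping); the tetrasubstituted alkene is inert to Li/NH3.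

Step 7
Reactants: 11 (8aR)-8a-methyl-3-(propan-2-yl)-1,2,4,5,8,8a-hexahydroazulen-6-yl trifluoromethanesulfonate
Product: 12 methyl (8aR)-8a-methyl-3-(propan-2-yl)-1,2,4,5,8,8a-hexahydroazulene-6-carboxylate
Conditions: Pd(OAc)2 (5 mol %), PPh3 (10 mol %), CO (1 atm), MeOH, Et3N, DMF, 40 °C
Reagents that add atoms: carbon monoxide, [C-]#[O+]; methanol, CO
Why: Oxidative addition of zerovalent palladium to the alkenyl triflate, CO insertion and methanolysis should install C14 as the conjugated ester (palladium-catalysed alkoxycarbonylation of an enol triflate).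

Step 8
Reactants: 12 methyl (8aR)-8a-methyl-3-(propan-2-yl)-1,2,4,5,8,8a-hexahydroazulene-6-carboxylate
Product: 13 [(8aR)-8a-methyl-3-(propan-2-yl)-1,2,4,5,8,8a-hexahydroazulen-6-yl]methanol
Conditions: i-Bu2AlH (2.5 equiv), CH2Cl2, −78 °C; aq. potassium sodium tartrate
Reagents that add atoms: none
Why: i-Bu2AlH should reduce the α,β-unsaturated ester by 1,2-addition to the primary allylic alcohol without touching either alkene.

Step 9
Reactants: 13 [(8aR)-8a-methyl-3-(propan-2-yl)-1,2,4,5,8,8a-hexahydroazulen-6-yl]methanol; 14 vanillic acid
Product: 15 [(8aR)-8a-methyl-3-(propan-2-yl)-1,2,4,5,8,8a-hexahydroazulen-6-yl]methyl 4-hydroxy-3-methoxybenzoate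
Conditions: PPh3 (1.2 equiv), DIAD (1.2 equiv), THF, 0 → 25 °C
Reagents that add atoms: none
Why: In this Mitsunobu esterification only the carboxylic acid of 14 is acidic enough to protonate the betaine, so the carboxylate should displace the activated primary allylic alcohol by SN2 and the phenol needs no protection; no stereocentre is involved.

**Compound list**

1 | (R)-(+)-limonene, (4R)-1-methyl-4-(prop-1-en-2-yl)cyclohex-1-ene | CC1=CC[C@@H](CC1)C(C)=C | starting material
2 | (4R)-1-methyl-4-(propan-2-yl)cyclohex-1-ene | CC1=CC[C@@H](CC1)C(C)C | intermediate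
3 | ozonide of 2 (1,2,4-trioxolane across the former ring double bond; acetal carbons of undefined configuration) | CC12CC[C@H](CC(OO1)O2)C(C)C | intermediate
4 | (3R)-6-oxo-3-(propan-2-yl)heptanal | O=CC[C@@H](CCC(C)=O)C(C)C | intermediate
5 | (5S)-2-methyl-5-(propan-2-yl)cyclopent-1-ene-1-carbaldehyde | O=CC1=C(C)CC[C@H]1C(C)C | intermediate
6 | methyl vinyl ketone (but-3-en-2-one) | CC(=O)C=C | starting material
7 | (1R,5S)-2-methyl-1-(3-oxobutyl)-5-(propan-2-yl)cyclopent-2-ene-1-carbaldehyde (formyl cis to isopropyl) | CC(=O)CC[C@]1(C=O)C(C)=CC[C@H]1C(C)C | intermediate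
8 | (4S,5R)-1-methyl-4-(propan-2-yl)spiro[4.5]deca-1,6-dien-8-one (enone CH= cis to isopropyl) | CC1=CC[C@@H](C(C)C)[C@@]12C=CC(=O)CC2 | intermediate
9 | (8aR)-8a-methyl-3-(propan-2-yl)-1,2,4,5-tetrahydroazulen-6(8aH)-one | O=C1C=C[C@@]2(C)CCC(C(C)C)=C2CC1 | intermediate
10 | lithium (8aR)-8a-methyl-3-(propan-2-yl)-1,2,4,5,8,8a-hexahydroazulen-6-olate | [Li+].[O-]C1=CC[C@@]2(C)CCC(C(C)C)=C2CC1 | intermediate
11 | (8aR)-8a-methyl-3-(propan-2-yl)-1,2,4,5,8,8a-hexahydroazulen-6-yl trifluoromethanesulfonate | O=S(=O)(OC1=CC[C@@]2(C)CCC(C(C)C)=C2CC1)C(F)(F)F | intermediate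
12 | methyl (8aR)-8a-methyl-3-(propan-2-yl)-1,2,4,5,8,8a-hexahydroazulene-6-carboxylate | COC(=O)C1=CC[C@@]2(C)CCC(C(C)C)=C2CC1 | intermediate
13 | [(8aR)-8a-methyl-3-(propan-2-yl)-1,2,4,5,8,8a-hexahydroazulen-6-yl]methanol | OCC1=CC[C@@]2(C)CCC(C(C)C)=C2CC1 | intermediate
14 | vanillic acid (4-hydroxy-3-methoxybenzoic acid) | COc1cc(C(=O)O)ccc1O | starting material
15 | [(8aR)-8a-methyl-3-(propan-2-yl)-1,2,4,5,8,8a-hexahydroazulen-6-yl]methyl 4-hydroxy-3-methoxybenzoate | COc1cc(C(=O)OCC2=CC[C@@]3(C)CCC(C(C)C)=C3CC2)ccc1O | target

**Step count and risks**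

Total step count: 9. Longest linear sequence: 9 steps (1 → 15).

Step 5 (bears the label). The hydrogen atom may be returned to cobalt before the C1 radical adds to C10, so that only the cyclopentene double bond isomerises and no skeletal change occurs; conjugate reduction of the enone by hydride is a second failure mode. The fallback uses a cationic 1,2-shift instead and sets out from 8. Li/NH3 reduction of the enone and trapping with PhNTf2 should give (4S,5R)-1-methyl-4-(propan-2-yl)spiro[4.5]deca-1,7-dien-8-yl trifluoromethanesulfonate F1. Methoxycarbonylation (Pd(OAc)2, PPh3, CO, MeOH, Et3N) should give the spiro ester F2, i-Bu2AlH the spiro allylic alcohol F3, and Ac2O/pyridine the spiro allylic acetate F4. Catalytic TfOH in CH2Cl2 at −40 °C, quenched under kinetic control, should protonate the cyclopentene alkene at C2; the allylic carbon C10 then shifts from C5 to the tertiary cation at C1 (Wagner–Meerwein rearrangement) and loss of the C4 hydrogen should give the ring-expanded acetate F5. K2CO3/MeOH then leads back to the route at 13.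

Step 4. The extended enolate may add through its γ-positions (C2 or C15), the enone may polymerise, or the facial selectivity at C5 may be poor. The fallback replaces the Michael addition by an SN2 alkylation and sets out from 5. Deconjugative α-alkylation of the potassium dienolate (KOtBu, THF, −20 °C) with 2-(2-iodoethyl)-2-methyl-1,3-dioxolane should give the ketal aldehyde F6. Aqueous HCl in THF then frees the ketone, which comes back to the route at 7, and KOH/MeOH closes 7 to 8 in a separate aldol condensation.

Step 9. The phenol oxygen may be alkylated in competition with the carboxylate, and the allylic alcohol may react with transposition (SN2′). The fallback acylates the alcohol instead of alkylating the acid and sets out from 13. Esterification with 4-acetoxy-3-methoxybenzoic acid (DCC, DMAP, CH2Cl2) should give the acetyl-protected ester F7, and pyrrolidine in CH2Cl2 at 0 °C should cleave the aryl acetate selectively, coming back to the route at 15.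

**Further compounds**

F1 | step 5 | (4S,5R)-1-methyl-4-(propan-2-yl)spiro[4.5]deca-1,7-dien-8-yl trifluoromethanesulfonate | CC1=CC[C@@H](C(C)C)[C@@]12CC=C(OS(=O)(=O)C(F)(F)F)CC2
F2 | step 5 | methyl (4S,5R)-1-methyl-4-(propan-2-yl)spiro[4.5]deca-1,7-diene-8-carboxylate | CC1=CC[C@@H](C(C)C)[C@@]12CC=C(C(=O)OC)CC2
F3 | step 5 | [(4S,5R)-1-methyl-4-(propan-2-yl)spiro[4.5]deca-1,7-dien-8-yl]methanol | CC1=CC[C@@H](C(C)C)[C@@]12CC=C(CO)CC2
F4 | step 5 | [(4S,5R)-1-methyl-4-(propan-2-yl)spiro[4.5]deca-1,7-dien-8-yl]methyl acetate | CC1=CC[C@@H](C(C)C)[C@@]12CC=C(COC(C)=O)CC2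
F5 | step 5 | [(8aR)-8a-methyl-3-(propan-2-yl)-1,2,4,5,8,8a-hexahydroazulen-6-yl]methyl acetate | CC(=O)OCC1=CC[C@@]2(C)CCC(C(C)C)=C2CC1
F6 | step 4 | (1R,5S)-2-methyl-1-[2-(2-methyl-1,3-dioxolan-2-yl)ethyl]-5-(propan-2-yl)cyclopent-2-ene-1-carbaldehyde | CC1(CC[C@]2(C=O)C(C)=CC[C@H]2C(C)C)OCCO1
F7 | step 9 | [(8aR)-8a-methyl-3-(propan-2-yl)-1,2,4,5,8,8a-hexahydroazulen-6-yl]methyl 4-acetoxy-3-methoxybenzoate | COc1cc(C(=O)OCC2=CC[C@@]3(C)CCC(C(C)C)=C3CC2)ccc1OC(C)=O
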